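**Retrosynthetic overview**

1. The side chain is a skipped 1,4-diene: the carbon attached to ring C5 carries an exocyclic =CH2, then comes one CH2, then the E CH=CH ending at the quaternary carbinol carbon. This 2-substituted 1,4-diene is the retron of a Ru-catalysed alkene–alkyne (Alder-ene type) coupling.
2. Cutting between the methylene-bearing sp2 carbon and the doubly allylic CH2 gives alkyne 12 (terminal C≡CH on C5 of the cyclohexenone ring) and alkene 16 (CH2=CH–CH2 on the carbinol carbon, with two transferable allylic H). Both isobutyrates are already in place, so the coupling is the last step and loses no atom.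
3. The feature that makes this possible: the only monosubstituted alkene is the vinyl group of 16; the ring C2=C3 is trisubstituted and electron-poor and stays out of the metallacycle.
4. Ring order: the cyclohexenone (the only ring) is built first by an organocatalytic Michael/aldol annulation that sets C5 as R; C2 is then hydroxymethylated (Morita–Baylis–Hillman) and acylated.
5. The (R)-carbinol comes from (S)-2-methylglycidol by Cu-catalysed vinyl Grignard opening and primary acylation.

Key step: step 8

Assumption: (S)-2-methylglycidol (13) is bought as the single enantiomer; it is otherwise available in one step by Sharpless epoxidation of 2-methylprop-2-en-1-ol.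

**Route**

Step 1
Reactants: 1 3-(trimethylsilyl)prop-2-ynal; 2 (triphenylphosphoranylidene)acetaldehyde
Product: 3 (E)-5-(trimethylsilyl)pent-2-en-4-ynal
Conditions: toluene, rt, 1 in slight excess
Reagents that add atoms: (triphenylphosphoranylidene)acetaldehyde 2, O=CC=P(c1ccccc1)(c1ccccc1)c1ccccc1
Why: Wittig olefination with a stabilised formyl ylide, which should be E-selective and should stop after one homologation because the ynal is more electrophilic than the product enynal.

Step 2
Reactants: 3 (E)-5-(trimethylsilyl)pent-2-en-4-ynal; 4 tert-butyl 3-oxobutanoate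
Product: 7 (5R)-5-[(trimethylsilyl)ethynyl]cyclohex-2-en-1-one, via Michael adduct 5 (not isolated), via cyclised keto ester 6 (not isolated)
Conditions: (S)-α,α-bis[3,5-bis(trifluoromethyl)phenyl]prolinol trimethylsilyl ether (10 mol%), toluene, rt; then p-TsOH·H2O (20 mol%), toluene, 80 °C
Reagents that add atoms: tert-butyl 3-oxobutanoate 4, CC(=O)CC(=O)OC(C)(C)C
Why: Organocatalytic cyclohexenone annulation (iminium-ion Michael addition of the β-keto ester, then acid-mediated intramolecular aldol condensation and tert-butyl ester cleavage/decarboxylation) of the kind established for β-substituted enals; C5 is set in the Michael step, where the diaryl(silyloxy)methyl group of the (S)-catalyst shields one face of the E, s-trans iminium ion so that 4 should add to the open face and give the (R)-configured propargylic carbon, the silyl cap disfavouring δ-attack.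

Step 3
Reactants: 7 (5R)-5-[(trimethylsilyl)ethynyl]cyclohex-2-en-1-one
Product: 8 (5R)-5-ethynylcyclohex-2-en-1-one
Conditions: TBAF (1.1 equiv), AcOH (1.2 equiv), THF, 0 °C
Reagents that add atoms: none
Why: Fluoride-induced protodesilylation of the alkynylsilane, buffered with acetic acid so that the enone and the C5 stereocentre are not exposed to base.

Step 4
Reactants: 8 (5R)-5-ethynylcyclohex-2-en-1-one; 9 formaldehyde
Product: 10 (5R)-5-ethynyl-2-(hydroxymethyl)cyclohex-2-en-1-one
Conditions: 37% aq. formaldehyde, DMAP (20 mol%), THF/H2O, rt
Reagents that add atoms: formaldehyde 9, C=O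
Why: Morita–Baylis–Hillman hydroxymethylation of a cyclohex-2-enone at C2 under nucleophilic amine catalysis, which does not touch C5 or the terminal alkyne.

Step 5
Reactants: 10 (5R)-5-ethynyl-2-(hydroxymethyl)cyclohex-2-en-1-one; 11 2-methylpropanoyl chloride
Product: 12 [(4R)-4-ethynyl-6-oxocyclohex-1-en-1-yl]methyl 2-methylpropanoate
Conditions: pyridine, CH2Cl2, 0 °C
Reagents that add atoms: 2-methylpropanoyl chloride 11, CC(C)C(=O)Cl
Why: O-acylation of the primary allylic alcohol with an acid chloride, with pyridine instead of a stronger nucleophilic catalyst to avoid SN2' chemistry at the newly formed allylic ester.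

Step 6
Reactants: 13 [(2S)-2-methyloxiran-2-yl]methanol; 14 vinylmagnesium bromide
Product: 15 (2R)-2-methylpent-4-ene-1,2-diol
Conditions: vinylMgBr (3 equiv), CuI (10 mol%), THF, −40 to 0 °C; then aqueous work-up (NH4Cl)
Reagents that add atoms: vinylmagnesium bromide 14, C=C[Mg]Br
Why: Cu-catalysed Grignard opening of a 2,2-disubstituted epoxide at its CH2 terminus, which leaves the C–O bond of the quaternary carbon intact (retention; the descriptor changes from S to R only through the priority rules), while a Payne rearrangement of the alkoxide would be degenerate and cannot erode the configuration.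

Step 7
Reactants: 15 (2R)-2-methylpent-4-ene-1,2-diol; 11 2-methylpropanoyl chloride
Product: 16 (2R)-2-hydroxy-2-methylpent-4-en-1-yl 2-methylpropanoate
Conditions: 11 (1.05 equiv), pyridine, CH2Cl2, −20 to 0 °C
Reagents that add atoms: 2-methylpropanoyl chloride 11, CC(C)C(=O)Cl
Why: Selective esterification of the primary hydroxyl of a primary/tertiary 1,2-diol, the tertiary alcohol being too hindered to be acylated under these conditions.

Step 8
Reactants: 12 [(4R)-4-ethynyl-6-oxocyclohex-1-en-1-yl]methyl 2-methylpropanoate; 16 (2R)-2-hydroxy-2-methylpent-4-en-1-yl 2-methylpropanoate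
Product: 17 [(4R)-4-[(4E,6R)-6-hydroxy-6-methyl-7-(2-methylpropanoyloxy)hepta-1,4-dien-2-yl]-6-oxocyclohex-1-en-1-yl]methyl 2-methylpropanoate (CNP0536801.1)
Conditions: [CpRu(MeCN)3]PF6 (10 mol%), 16 (1.3 equiv), degassed acetone, rt
Reagents that add atoms: none
Why: Ru-catalysed alkene–alkyne coupling (formal intermolecular Alder-ene reaction): 12 and the vinyl group of 16 bind the CpRu+ fragment and cyclise oxidatively to a ruthenacyclopentene whose new C–C bond joins the internal alkyne carbon to the terminal alkene carbon; β-hydride elimination of an allylic hydrogen next to the quaternary carbinol then creates the E CH=CH, and C–H reductive elimination at the former terminal alkyne carbon releases the exocyclic =CH2. The closest known reaction type is this same coupling of terminal alkynes, including ones branched at the propargylic carbon, with monosubstituted alkenes bearing free hydroxyl, ester and ketone groups, which gives branched 1,4-dienes. No ring is closed and no stereocentre is formed; ring C5 and the quaternary carbinol take no part in the bond reorganisation and keep their configuration. The step needs branched rather than linear regiochemistry, which the terminal alkyne supplies because its unsubstituted carbon binds Ru and the substituted carbon takes the position β to Ru, away from the Cp ligand; it also needs E geometry, which follows from the β-hydride elimination conformer that turns the bulky carbinol away from the metal. Chemoselectivity rests on the fact that only a monosubstituted alkene enters the cycle: the trisubstituted, electron-poor C2=C3 of the ring and the 1,1- and 1,2-disubstituted alkenes of the product are inert, and the neutral, redox-free conditions should leave both isobutyrates and the tertiary alcohol untouched.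

**Compound list**

1 | 3-(trimethylsilyl)prop-2-ynal | C[Si](C)(C)C#CC=O | starting material
2 | (triphenylphosphoranylidene)acetaldehyde | O=CC=P(c1ccccc1)(c1ccccc1)c1ccccc1 | starting material
3 | (E)-5-(trimethylsilyl)pent-2-en-4-ynal | C[Si](C)(C)C#C/C=C/C=O | intermediate
4 | tert-butyl 3-oxobutanoate | CC(=O)CC(=O)OC(C)(C)C | starting material
5 | tert-butyl (3R)-2-acetyl-5-oxo-3-[(trimethylsilyl)ethynyl]pentanoate (Michael adduct; C2 epimers; not isolated) | C[Si](C)(C)C#C[C@@H](C(C(C)=O)C(=O)OC(C)(C)C)CC=O | intermediate
6 | tert-butyl (6R)-2-oxo-6-[(trimethylsilyl)ethynyl]cyclohex-3-ene-1-carboxylate (cyclised keto ester; C1 epimers; not isolated) | C[Si](C)(C)C#C[C@@H]1CC=CC(=O)C1C(=O)OC(C)(C)C | intermediate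
7 | (5R)-5-[(trimethylsilyl)ethynyl]cyclohex-2-en-1-one | C[Si](C)(C)C#C[C@@H]1CC=CC(=O)C1 | intermediate
8 | (5R)-5-ethynylcyclohex-2-en-1-one | C#C[C@@H]1CC=CC(=O)C1 | intermediate
9 | formaldehyde | C=O | starting material
10 | (5R)-5-ethynyl-2-(hydroxymethyl)cyclohex-2-en-1-one | C#C[C@@H]1CC=C(CO)C(=O)C1 | intermediate
11 | 2-methylpropanoyl chloride | CC(C)C(=O)Cl | starting material
12 | [(4R)-4-ethynyl-6-oxocyclohex-1-en-1-yl]methyl 2-methylpropanoate | C#C[C@@H]1CC=C(COC(=O)C(C)C)C(=O)C1 | intermediate
13 | [(2S)-2-methyloxiran-2-yl]methanol ((S)-2-methylglycidol) | C[C@]1(CO)CO1 | starting material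
14 | vinylmagnesium bromide | C=C[Mg]Br | starting material
15 | (2R)-2-methylpent-4-ene-1,2-diol | C=CC[C@@](C)(O)CO | intermediate
16 | (2R)-2-hydroxy-2-methylpent-4-en-1-yl 2-methylpropanoate | C=CC[C@@](C)(O)COC(=O)C(C)C | intermediate
17 | [(4R)-4-[(4E,6R)-6-hydroxy-6-methyl-7-(2-methylpropanoyloxy)hepta-1,4-dien-2-yl]-6-oxocyclohex-1-en-1-yl]methyl 2-methylpropanoate | C=C(C/C=C/[C@@](C)(O)COC(=O)C(C)C)[C@@H]1CC=C(COC(=O)C(C)C)C(=O)C1 | target

**Step count and risks**

Total steps: 8. Longest linear sequence: 6 (steps 1–5 and 8).

Most likely to fail, step 8. The oxidative cyclisation may form the C–C bond at the terminal instead of the internal alkyne carbon, a tendency that the branched propargylic carbon (ring C5) increases; this would give the linear E,E-1,4-diene. The cationic Ru centre may also ionise the allylic isobutyrate on the ring. The fallback sets out from 12 and 13 and comes back at 17, making the contested bond by cross-coupling and the E-alkene by metathesis. Gem-selective hydrosilylation of 12 (Et3SiH, [Cp*Ru(MeCN)3]PF6, CH2Cl2) should give [(4R)-6-oxo-4-[1-(triethylsilyl)ethenyl]cyclohex-1-en-1-yl]methyl 2-methylpropanoate F1. Iododesilylation (NIS, hexafluoroisopropanol, 0 °C) should give [(4R)-4-(1-iodoethenyl)-6-oxocyclohex-1-en-1-yl]methyl 2-methylpropanoate F2. Stille coupling with allyltributylstannane (Pd2(dba)3, AsPh3, CuI, DMF) should give [(4R)-6-oxo-4-(penta-1,4-dien-2-yl)cyclohex-1-en-1-yl]methyl 2-methylpropanoate F3, with the regiochemistry fixed by the position of the iodide. In parallel, 13 is homologated with dimethylsulfonium methylide (Me3SI, n-BuLi, THF) to (2R)-2-methylbut-3-ene-1,2-diol F4 and acylated at the primary hydroxyl with 11 to (2R)-2-hydroxy-2-methylbut-3-en-1-yl 2-methylpropanoate F5. E-selective cross-metathesis of the monosubstituted alkene of F3 with an excess of F5 (Hoveyda–Grubbs II catalyst, CH2Cl2, 40 °C) should then give 17.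

Second, step 2. The β-keto ester may attack the δ-carbon of the enynyl iminium ion (1,6-addition), or the slim alkynyl group may give poor facial discrimination. The fallback sets out from 4 and comes back at 8, so step 3 is not needed; it builds the alkyne after the annulation instead of carrying it through. The same two-stage annulation, with the same (S)-catalyst, is run on commercial (E)-4,4-dimethoxybut-2-enal, an enal of the well-behaved alkyl type in which δ-attack is impossible; this should give (5R)-5-(dimethoxymethyl)cyclohex-2-en-1-one F6. Mild aqueous acid (PPTS, acetone/H2O) should free (1R)-5-oxocyclohex-3-ene-1-carbaldehyde F7. Seyferth–Gilbert homologation with the Ohira–Bestmann reagent (K2CO3, MeOH, 0 °C) should then give 8.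

Third, step 4. Turnover of the amine adduct of the 5-substituted enone may be slow, so that dimerisation of the enone or further reaction of the product with formaldehyde competes. The fallback sets out from 7 and comes back at 10, installing the hydroxymethyl group by cross-coupling. α-Iodination of 7 (I2, pyridine, CH2Cl2) should give (5R)-2-iodo-5-[(trimethylsilyl)ethynyl]cyclohex-2-en-1-one F8. Stille coupling with (tributylstannyl)methanol (Pd(PPh3)4, dioxane, 80 °C) should give (5R)-2-(hydroxymethyl)-5-[(trimethylsilyl)ethynyl]cyclohex-2-en-1-one F9, the silyl cap keeping the alkyne out of the palladium chemistry. Desilylation under the conditions of step 3 should then give 10.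

Further compounds
F1 | step 8 | [(4R)-6-oxo-4-[1-(triethylsilyl)ethenyl]cyclohex-1-en-1-yl]methyl 2-methylpropanoate | C=C([Si](CC)(CC)CC)[C@@H]1CC=C(COC(=O)C(C)C)C(=O)C1
F2 | step 8 | [(4R)-4-(1-iodoethenyl)-6-oxocyclohex-1-en-1-yl]methyl 2-methylpropanoate | C=C(I)[C@@H]1CC=C(COC(=O)C(C)C)C(=O)C1
F3 | step 8 | [(4R)-6-oxo-4-(penta-1,4-dien-2-yl)cyclohex-1-en-1-yl]methyl 2-methylpropanoate | C=CCC(=C)[C@@H]1CC=C(COC(=O)C(C)C)C(=O)C1
F4 | step 8 | (2R)-2-methylbut-3-ene-1,2-diol | C=C[C@@](C)(O)CO
F5 | step 8 | (2R)-2-hydroxy-2-methylbut-3-en-1-yl 2-methylpropanoate | C=C[C@@](C)(O)COC(=O)C(C)C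
F6 | step 2 | (5R)-5-(dimethoxymethyl)cyclohex-2-en-1-one | COC(OC)[C@@H]1CC=CC(=O)C1
F7 | step 2 | (1R)-5-oxocyclohex-3-ene-1-carbaldehyde | O=C[C@@H]1CC=CC(=O)C1
F8 | step 4 | (5R)-2-iodo-5-[(trimethylsilyl)ethynyl]cyclohex-2-en-1-one | C[Si](C)(C)C#C[C@@H]1CC=C(I)C(=O)C1
F9 | step 4 | (5R)-2-(hydroxymethyl)-5-[(trimethylsilyl)ethynyl]cyclohex-2-en-1-one | C[Si](C)(C)C#C[C@@H]1CC=C(CO)C(=O)C1
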